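**Strategy.** Numbering: ring A = C1 (acetoxymethyl carbon), C2 (ketone), C3, C4, C4a, C8a; ring B = C4a, C5 (side-chain carbon), C6, C7 (C–OH), C8 (C=O), C8a. Ring B is opened by a [4+2] disconnection that makes C6–C7 and C4a–C5 together: the C8 carbonyl allows C7=C8(OSi)–C8a=C4a to serve as a 2-silyloxydiene on enantiopure ring A, and C5/C6 with their methyls are tiglaldehyde. A chiral oxazaborolidinium-catalysed Diels–Alder reaction closes ring B and sets quaternary C5 by catalyst control; the formyl group becomes the side chain, and the transient C4a and C6 centres are later flattened. C1 stems from a desymmetrising dione reduction.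

Key step: step 7

Remark (assumption): in steps 2 and 7 the sense of induction on these new substrates rests on the accepted catalyst models; the enantiomer named is the one the model predicts, and the mirror-image catalyst would be taken, with no other change, if the sense were reversed. The target is (1S,5S) in the numbering above; side-chain carbons are C1'–C5'.

Step 1
Reactants: 1 2-methylcyclohexane-1,3-dione; 2 formaldehyde (37% aqueous)
Product: 3 2-(hydroxymethyl)-2-methylcyclohexane-1,3-dione
Conditions: 37% aq. HCHO (excess), cat. Et3N, H2O/THF, 0 °C → rt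
Reagents that add atoms: none
Why: Aldol hydroxymethylation of the acidic inter-carbonyl carbon, the only position that can react twice-activated, builds the quaternary carbon that becomes C1; the product is still prochiral, so no stereocentre is set.

Step 2
Reactants: 3 2-(hydroxymethyl)-2-methylcyclohexane-1,3-dione
Product: 4 (2S,3S)-3-hydroxy-2-(hydroxymethyl)-2-methylcyclohexan-1-one
Conditions: RuCl(p-cymene)[(S,S)-TsDPEN] (1 mol%), HCO2H/Et3N (5:2), CH2Cl2, rt; chromatography
Reagents that add atoms: none
Why: Desymmetrising asymmetric transfer hydrogenation reduces one of the two enantiotopic carbonyls and fixes the carbinol as (3S); hydride delivery anti to the hydroxymethyl arm should favour the (2S,3S) isomer, which is freed from the minor diastereomer by chromatography, so the quaternary carbon (future C1) is obtained as (2S).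

Step 3
Reactants: 4 (2S,3S)-3-hydroxy-2-(hydroxymethyl)-2-methylcyclohexan-1-one
Product: 5 acetonide-protected ketone
Conditions: 2,2-dimethoxypropane, PPTS (cat.), acetone, rt
Reagents that add atoms: 2,2-dimethoxypropane, COC(C)(C)OC
Why: Acid-catalysed transketalisation ties the cis-1,3-diol into a 1,3-dioxane, so that one protecting group covers both hydroxyls through all basic and organometallic steps.

Step 4
Reactants: 5 acetonide-protected ketone
Product: 7 bicyclic enol triflate, via potassium enolate 6 (not isolated)
Conditions: KHMDS, THF, −78 °C; then PhNTf2, −78 → 0 °C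
Reagents that add atoms: N-phenylbis(trifluoromethanesulfonimide), O=S(=O)(N(c1ccccc1)S(=O)(=O)C(F)(F)F)C(F)(F)F
Why: Enol triflate formation is regiospecific because the other α-carbon is quaternary, which places the future C8a=C4a double bond.

Step 5
Reactants: 7 bicyclic enol triflate; 8 tributyl(1-ethoxyvinyl)stannane
Product: 10 ring A methyl ketone, via ethoxy diene 9 (not isolated)
Conditions: Pd(PPh3)4 (5 mol%), LiCl (3 equiv), THF, reflux; then 0.5 M aq. HCl, THF, 0 °C, brief
Reagents that add atoms: water, O
Why: Stille coupling of the hindered alkenyl triflate with the acyl-anion equivalent installs C8 and C7, and the α-alkoxy enol ether is hydrolysed by cold dilute acid much faster than the dioxane acetal.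

Step 6
Reactants: 10 ring A methyl ketone
Product: 11 ring A 2-silyloxy diene
Conditions: TBSOTf, Et3N, CH2Cl2, 0 °C
Reagents that add atoms: tert-butyldimethylsilyl triflate, CC(C)(C)[Si](C)(C)OS(=O)(=O)C(F)(F)F
Why: Soft enolisation with silyl triflate and amine removes a proton from the acetyl methyl group (kinetic α'-position) and gives the cross-conjugated 2-silyloxy-1,3-diene C7=C8(OTBS)–C8a=C4a.

Step 7
Reactants: 11 ring A 2-silyloxy diene; 12 tiglaldehyde ((E)-2-methylbut-2-enal)
Product: 13 Diels–Alder adduct
Conditions: (R)-B-(o-tolyl)oxazaborolidine from (R)-α,α-diphenylprolinol (20 mol%), Tf2NH (20 mol%), CH2Cl2, −78 → −20 °C; Et3N quench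
Reagents that add atoms: none
Why: The N-protonated oxazaborolidine binds the formyl oxygen of 12 (formyl C–H···O contact, s-trans enal) and lowers its LUMO, so a concerted but asynchronous normal-demand [4+2] cycloaddition takes place in which C7 of the diene leads onto C6 (the β-carbon) and C4a then closes onto C5 (the α-carbon). The closest known reaction type is the cationic oxazaborolidine-catalysed enantioselective Diels–Alder reaction of α-substituted α,β-enals with 2-silyloxy-1,3-dienes. Ring B is closed by the cycloaddition itself (six-membered, suprafacial on both partners), so the E geometry of 12 places the C6 and C5 methyl groups cis. C5 is controlled by the catalyst alone: the (R)-catalyst is expected to cover the Re face of the enal α-carbon, so C4a adds to its Si face, which corresponds to (5S) in the target once the formyl group has become C1'. The step needs regio- and enantioface selectivity but neither endo/exo nor diene-face selectivity, because C4a and C6 are flattened in steps 12 and 16; the regiochemistry is secured by the C8 silyloxy group, which makes C7 the nucleophilic terminus, reinforced by the alkyl-substituted C4a terminus pairing with the α-carbon. The remote C1 and C2 centres of 11 are not required to exert any control.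

Step 8
Reactants: 13 Diels–Alder adduct
Product: 14 C5-vinyl silyl enol ether
Conditions: Ph3PCH3Br, KOtBu, THF, 0 °C → rt
Reagents that add atoms: methyltriphenylphosphonium bromide, C[P+](c1ccccc1)(c1ccccc1)c1ccccc1.[Br-]
Why: Wittig methylenation of the non-enolisable neopentyl aldehyde supplies C2' and leaves the silyl enol ether and acetonide untouched.

Step 9
Reactants: 15 but-2-yn-1-ol
Product: 16 1-(tert-butyldiphenylsilyloxy)but-2-yne
Conditions: TBDPSCl, imidazole, CH2Cl2, rt
Reagents that add atoms: tert-butyl(chloro)diphenylsilane, CC(C)(C)[Si](Cl)(c1ccccc1)c1ccccc1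
Why: Silylation of the primary alcohol; this silyl ether is chosen because it survives the acid of step 14 and can be removed last.

Step 10
Reactants: 16 1-(tert-butyldiphenylsilyloxy)but-2-yne
Product: 18 (E)-3-iodobut-2-enyl silyl ether, via alkenylzirconocene chloride 17 (not isolated)
Conditions: Cp2Zr(H)Cl (2.5 equiv), THF, rt → 50 °C; then I2, 0 °C
Reagents that add atoms: iodine, II
Why: Hydrozirconation is a syn addition that, after equilibration with excess hydride, places zirconium on the less hindered methyl-bearing carbon, and iodinolysis with retention gives the (E)-iodide with iodine trans to the CH2O group.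

Step 11
Reactants: 14 C5-vinyl silyl enol ether; 18 (E)-3-iodobut-2-enyl silyl ether
Product: 20 side-chain-coupled silyl enol ether, via B-alkyl-9-BBN 19 (not isolated)
Conditions: 9-BBN, THF, 0 °C → rt; then 18, Pd(dppf)Cl2 (5 mol%), AsPh3, Cs2CO3, DMF/THF/H2O, rt
Reagents that add atoms: none
Why: Anti-Markovnikov hydroboration of the only monosubstituted alkene followed by B-alkyl Suzuki–Miyaura coupling joins C2' to C3' with retention of the E geometry of the iodide.

Step 12
Reactants: 20 side-chain-coupled silyl enol ether
Product: 21 C4a=C8a enone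
Conditions: Pd(OAc)2 (1.1 equiv), MeCN, rt → 40 °C
Reagents that add atoms: none
Why: Saegusa–Ito oxidation: palladation at C8a and syn β-hydride elimination of the C4a hydrogen, the only β-hydrogen available, gives the tetrasubstituted enone, removes the C4a stereocentre and so merges the C4a epimers into one compound.

Step 13
Reactants: 21 C4a=C8a enone
Product: 23 C7-hydroxy enone, via lithium enolate 22 (not isolated)
Conditions: LiHMDS, THF, −78 °C; then 2-(phenylsulfonyl)-3-phenyloxaziridine, −78 °C; aq. NH4Cl
Reagents that add atoms: 2-(phenylsulfonyl)-3-phenyloxaziridine, O=S(=O)(N1OC1c1ccccc1)c1ccccc1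
Why: Kinetic α'-deprotonation at C7 gives the cross-conjugated enolate, which is hydroxylated by the N-sulfonyloxaziridine (enolate oxidation); the C7 configuration is irrelevant because the carbon is oxidised in step 16.

Step 14
Reactants: 23 C7-hydroxy enone
Product: 24 triol
Conditions: PPTS (cat.), MeOH, 45 °C
Reagents that add atoms: none
Why: Acid-catalysed transketalisation to methanol releases the C1 hydroxymethyl and C2 hydroxyl groups, while the tert-butyldiphenylsilyl ether is stable to this mild acid.

Step 15
Reactants: 24 triol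
Product: 25 primary monoacetate
Conditions: AcCl (1.05 equiv), 2,4,6-collidine, CH2Cl2, −78 °C
Reagents that add atoms: acetyl chloride, CC(Cl)=O
Why: Chemoselective acylation of the only primary hydroxyl; the C2 hydroxyl (next to the quaternary carbon) and the C7 hydroxyl (next to the ketone, between two substituted carbons) should react much more slowly at low temperature with a hindered base.

Step 16
Reactants: 25 primary monoacetate
Product: 27 silyl-protected diosphenol, via triketone 26 (not isolated)
Conditions: (COCl)2, DMSO, CH2Cl2, −78 °C; then Et3N, −78 → 0 °C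
Reagents that add atoms: none
Why: Swern oxidation converts both secondary carbinols (C2 and C7) to ketones in one operation, and the C7,C8-dione enolises toward C6, its only α-hydrogen, to the diosphenol, which removes the C6 stereocentre.

Step 17
Reactants: 27 silyl-protected diosphenol
Product: 28 target (CNP0512382.1)
Conditions: HF·pyridine, pyridine/THF, 0 °C → rt
Reagents that add atoms: none
Why: Fluoride-mediated desilylation under buffered, non-basic conditions frees the allylic alcohol without acetate migration or harm to the diosphenol.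

**Compound list**

1 | 2-methylcyclohexane-1,3-dione | CC1C(=O)CCCC1=O | starting material
2 | formaldehyde (37% aqueous) | C=O | starting material
3 | 2-(hydroxymethyl)-2-methylcyclohexane-1,3-dione | CC1(CO)C(=O)CCCC1=O | intermediate
4 | (2S,3S)-3-hydroxy-2-(hydroxymethyl)-2-methylcyclohexan-1-one (OH cis to CH2OH) | OC[C@@]1(C)[C@@H](O)CCCC1=O | intermediate
5 | acetonide-protected ketone (cis-fused 1,3-dioxane of 4) | CC1(C)OC[C@@]2(C)[C@@H](O1)CCCC2=O | intermediate
6 | potassium enolate of 5 (not isolated) | CC1(C)OC[C@@]2(C)[C@@H](O1)CCC=C2[O-].[K+] | intermediate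
7 | bicyclic enol triflate | CC1(C)OC[C@@]2(C)[C@@H](O1)CCC=C2OS(=O)(=O)C(F)(F)F | intermediate
8 | tributyl(1-ethoxyvinyl)stannane | CCCC[Sn](CCCC)(CCCC)C(=C)OCC | starting material
9 | ethoxy diene (not isolated) | CC1(C)OC[C@@]2(C)[C@@H](O1)CCC=C2C(=C)OCC | intermediate
10 | ring A methyl ketone (1-acetylcyclohexene with C1 and C2 in place) | CC1(C)OC[C@@]2(C)[C@@H](O1)CCC=C2C(C)=O | intermediate
11 | ring A 2-(tert-butyldimethylsilyloxy) diene | CC1(C)OC[C@@]2(C)[C@@H](O1)CCC=C2C(=C)O[Si](C)(C)C(C)(C)C | intermediate
12 | tiglaldehyde, (E)-2-methylbut-2-enal | C/C=C(\C)C=O | starting material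
13 | Diels–Alder adduct: C5 formyl, C5 and C6 methyls cis, C8 silyl enol ether, C4a epimers (left open in the SMILES) | CC1(C)OC[C@@]2(C)[C@@H](O1)CCC3C2=C(O[Si](C)(C)C(C)(C)C)C[C@H](C)[C@@]3(C)C=O | intermediate
14 | C5-vinyl silyl enol ether | CC1(C)OC[C@@]2(C)[C@@H](O1)CCC3C2=C(O[Si](C)(C)C(C)(C)C)C[C@H](C)[C@@]3(C)C=C | intermediate
15 | but-2-yn-1-ol | CC#CCO | starting material
16 | 1-(tert-butyldiphenylsilyloxy)but-2-yne | CC#CCO[Si](c1ccccc1)(c1ccccc1)C(C)(C)C | intermediate
17 | (E)-alkenylzirconocene chloride (not isolated) | C/C(=C\CO[Si](c1ccccc1)(c1ccccc1)C(C)(C)C)[Zr](Cl)(C1C=CC=C1)C1C=CC=C1 | intermediate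
18 | (E)-tert-butyl((3-iodobut-2-en-1-yl)oxy)diphenylsilane | C/C(I)=C\CO[Si](c1ccccc1)(c1ccccc1)C(C)(C)C | intermediate
19 | B-alkyl-9-BBN from 14 (not isolated) | CC1(C)OC[C@@]2(C)[C@@H](O1)CCC3C2=C(O[Si](C)(C)C(C)(C)C)C[C@H](C)[C@@]3(C)CCB1C2CCCC1CCC2 | intermediate
20 | side-chain-coupled silyl enol ether | CC1(C)OC[C@@]2(C)[C@@H](O1)CCC3C2=C(O[Si](C)(C)C(C)(C)C)C[C@H](C)[C@@]3(C)CC/C(C)=C/CO[Si](c1ccccc1)(c1ccccc1)C(C)(C)C | intermediate
21 | C4a=C8a enone | CC1(C)OC[C@@]2(C)[C@@H](O1)CCC3=C2C(=O)C[C@H](C)[C@@]3(C)CC/C(C)=C/CO[Si](c1ccccc1)(c1ccccc1)C(C)(C)C | intermediate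
22 | lithium enolate of 21 (not isolated) | CC1(C)OC[C@@]2(C)[C@@H](O1)CCC3=C2C([O-])=C[C@H](C)[C@@]3(C)CC/C(C)=C/CO[Si](c1ccccc1)(c1ccccc1)C(C)(C)C.[Li+] | intermediate
23 | C7-hydroxy enone (C7 epimers, left open in the SMILES) | CC1(C)OC[C@@]2(C)[C@@H](O1)CCC3=C2C(=O)C(O)[C@H](C)[C@@]3(C)CC/C(C)=C/CO[Si](c1ccccc1)(c1ccccc1)C(C)(C)C | intermediate
24 | triol | OC[C@@]1(C)[C@@H](O)CCC2=C1C(=O)C(O)[C@H](C)[C@@]2(C)CC/C(C)=C/CO[Si](c1ccccc1)(c1ccccc1)C(C)(C)C | intermediate
25 | primary monoacetate | CC(=O)OC[C@@]1(C)[C@@H](O)CCC2=C1C(=O)C(O)[C@H](C)[C@@]2(C)CC/C(C)=C/CO[Si](c1ccccc1)(c1ccccc1)C(C)(C)C | intermediate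
26 | triketone (not isolated) | CC(=O)OC[C@@]1(C)C(=O)CCC2=C1C(=O)C(=O)[C@H](C)[C@@]2(C)CC/C(C)=C/CO[Si](c1ccccc1)(c1ccccc1)C(C)(C)C | intermediate
27 | silyl-protected diosphenol (O-TBDPS target) | CC(=O)OC[C@@]1(C)C(=O)CCC2=C1C(=O)C(O)=C(C)[C@@]2(C)CC/C(C)=C/CO[Si](c1ccccc1)(c1ccccc1)C(C)(C)C | intermediate
28 | CNP0512382.1, (1S,5S) in the numbering used here | CC(=O)OC[C@@]1(C)C(=O)CCC2=C1C(=O)C(O)=C(C)[C@@]2(C)CC/C(C)=C/CO | target

**Step count.** Total: 17 steps. Longest linear sequence: 15 steps (steps 1–8 and 11–17); steps 9 and 10 form the two-step side branch to iodide 18.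

**Steps most likely to fail**

Step 7. The trisubstituted enal may add too slowly to the hindered diene, so that Mukaiyama-type 1,2-addition to the formyl group or protodesilylation of the diene takes over, or the catalyst may discriminate the two faces of the enal incompletely. The fallback sets out from 11 and comes back at 21. The cycloaddition is run with the achiral promoter Me2AlCl (CH2Cl2, −78 → −20 °C), which should give 13 together with its C5,C6-epimeric adduct F1; because C1 and C2 are fixed, the two are diastereomers. The mixture is taken through steps 8, 11 and 12 as it is, F1 passing through the epimeric vinyl compound F2, the epimeric alkylborane F3 and the epimeric coupled silyl enol ether F4 to the epimeric enone F5. At the enone stage, where C4a is planar and only C5/C6 differ, F5 is removed from 21 by chromatography (preparative HPLC if needed).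

Step 2. The reducing catalyst may fail to tell the two enantiotopic carbonyl groups apart, since methyl and hydroxymethyl are close in size, so that much of the material ends as the diastereomer with the wrong quaternary configuration. The fallback sets out from 3 and comes back at 4. The hydroxyl of 3 is silylated (TBDPSCl, imidazole, CH2Cl2) to the silyl ether dione F6, whose bulky arm should direct a Corey–Bakshi–Shibata reduction ((R)-2-methyl-CBS-oxazaborolidine, catecholborane, toluene, −78 °C) to the carbonyl face anti to it, giving the (2S,3S)-hydroxy ketone silyl ether F7. TBAF in THF then returns diol 4.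

Step 12. Palladation at the fully substituted C8a, which lies next to the quaternary C1, may be too slow, so that the silyl enol ether is merely hydrolysed to the saturated ketone. The fallback sets out from 20 and comes back at 21. Bromination of the silyl enol ether with NBS (THF, −78 °C) gives the tertiary α-bromo ketone F8. Dehydrobromination (Li2CO3, LiBr, DMF, 100 °C) can take only the C4a hydrogen and should give enone 21.

Further compounds
F1 | step 7 | C5,C6-epimeric Diels–Alder adduct | CC1(C)OC[C@@]2(C)[C@@H](O1)CCC3C2=C(O[Si](C)(C)C(C)(C)C)C[C@@H](C)[C@]3(C)C=O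
F2 | step 7 | C5,C6-epimeric C5-vinyl silyl enol ether | CC1(C)OC[C@@]2(C)[C@@H](O1)CCC3C2=C(O[Si](C)(C)C(C)(C)C)C[C@@H](C)[C@]3(C)C=C
F3 | step 7 | C5,C6-epimeric B-alkyl-9-BBN | CC1(C)OC[C@@]2(C)[C@@H](O1)CCC3C2=C(O[Si](C)(C)C(C)(C)C)C[C@@H](C)[C@]3(C)CCB1C2CCCC1CCC2
F4 | step 7 | C5,C6-epimeric coupled silyl enol ether | CC1(C)OC[C@@]2(C)[C@@H](O1)CCC3C2=C(O[Si](C)(C)C(C)(C)C)C[C@@H](C)[C@]3(C)CC/C(C)=C/CO[Si](c1ccccc1)(c1ccccc1)C(C)(C)C
F5 | step 7 | C5,C6-epimeric enone | CC1(C)OC[C@@]2(C)[C@@H](O1)CCC3=C2C(=O)C[C@@H](C)[C@]3(C)CC/C(C)=C/CO[Si](c1ccccc1)(c1ccccc1)C(C)(C)C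
F6 | step 2 | 2-((tert-butyldiphenylsilyloxy)methyl)-2-methylcyclohexane-1,3-dione | CC1(CO[Si](c2ccccc2)(c2ccccc2)C(C)(C)C)C(=O)CCCC1=O
F7 | step 2 | (2S,3S)-2-((tert-butyldiphenylsilyloxy)methyl)-3-hydroxy-2-methylcyclohexan-1-one | CC(C)(C)[Si](OC[C@@]1(C)[C@@H](O)CCCC1=O)(c1ccccc1)c1ccccc1
F8 | step 12 | C8a-bromo C8 ketone (C4a and C8a epimers) | CC1(C)OC[C@@]2(C)[C@@H](O1)CCC3C2(Br)C(=O)C[C@H](C)[C@@]3(C)CC/C(C)=C/CO[Si](c1ccccc1)(c1ccccc1)C(C)(C)C
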